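**Plan**
- Retrosynthesis: after removal of the silyl groups, the ring B C5–CH= bond is cut (Heck coupling) to an aryl bromide and a ring D styrene. Four of the six bonds of ring C (C1–C2, C2–C3, C4–C5, C5–C6) are then cut back to an (E)-α,β-unsaturated α′-diazo ketone and a silyloxyacetylene.
- Further back, the chain C=C (Wittig), the Cα–ring A bond (conjugate arylation of a coumarin) and the coumarin C3=C4 bond are cut.
- Enabling feature: ring C is a 4-alkylresorcinol with the CH2 branch on C1, OH on C2 and C4, and H on C3. C2 maps onto the ketone carbon, C5 onto the diazo carbon, C6 and C1 onto the enone α- and β-carbons, and C3/C4 onto HC≡C–OSi.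
- Forward: ring B is made into a coumarin, ring A is added at C4, the lactone is opened and the chain is grown to the diazo enone. Ring C is then built by benzannulation, ring D is joined by Heck coupling, and all silyl ethers are removed.
- Stereochemistry: the single (S) centre comes from the rhodium/(S)-SEGPHOS 1,4-addition and is never adjacent to a reacting centre afterwards; the E stilbene comes from the Heck step.

Key step: step 9

Assumption: the facial sense known for SEGPHOS–rhodium arylation of coumarins ((R)-ligand gives (R)-4-arylchroman-2-ones) is taken to hold here, so the (S)-ligand is used.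

Abbreviations in names: TBS = tert-butyldimethylsilyl; TIPS = triisopropylsilyl; ArA = 4-(TBS-oxy)-3-methoxyphenyl (ring A); ArB = 5-bromo-2-(TBS-oxy)-3-methoxyphenyl (ring B).

**Route**

Step 1
Reactants: 1 5-bromo-2-hydroxy-3-methoxybenzaldehyde (5-bromo-o-vanillin)
Product: 2 6-bromo-8-methoxy-2H-chromen-2-one (6-bromo-8-methoxycoumarin)
Conditions: Ph3P=CHCO2Et, N,N-diethylaniline, reflux
Reagents that add atoms: ethyl (triphenylphosphoranylidene)acetate, CCOC(=O)C=P(c1ccccc1)(c1ccccc1)c1ccccc1
Why: Wittig olefination of the salicylaldehyde, followed in the same pot by thermal E-to-Z isomerisation and lactonisation of the o-hydroxycinnamate, is a standard coumarin synthesis that leaves the aryl bromide and methyl ether untouched.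

Step 2
Reactants: 2 6-bromo-8-methoxycoumarin; 3 4-hydroxy-3-methoxyphenylboronic acid
Product: 4 (S)-6-bromo-4-(4-hydroxy-3-methoxyphenyl)-8-methoxychroman-2-one
Conditions: Rh(acac)(C2H4)2 (3 mol%), (S)-SEGPHOS (3.3 mol%), 3 (5 equiv, in portions), 1,4-dioxane/H2O 10:1, 60 °C
Reagents that add atoms: none
Why: In this Hayashi–Miyaura asymmetric 1,4-addition, the aryl–rhodium species (monovalent rhodium) should insert the coumarin C3=C4 bond on the face dictated by (S)-SEGPHOS to set the (S) centre at C4, while the neutral aqueous medium tolerates the free phenol and the aryl bromide and excess boronic acid offsets protodeboronation.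

Step 3
Reactants: 4 (S)-6-bromo-4-(4-hydroxy-3-methoxyphenyl)-8-methoxychroman-2-one
Product: 5 (S)-3-(5-bromo-2-hydroxy-3-methoxyphenyl)-3-(4-hydroxy-3-methoxyphenyl)-N-methoxy-N-methylpropanamide
Conditions: MeNH(OMe), AlMe3 (4 equiv), CH2Cl2, 0 °C → rt; aq. potassium sodium tartrate
Reagents that add atoms: N,O-dimethylhydroxylamine, CNOC
Why: Aluminium amide aminolysis of the reactive aryl lactone (Weinreb amide formation) should open the ring cleanly, the phenols merely consuming extra AlMe3 and the benzylic stereocentre being non-acidic.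

Step 4
Reactants: 5 (S)-3-(5-bromo-2-hydroxy-3-methoxyphenyl)-3-(4-hydroxy-3-methoxyphenyl)-N-methoxy-N-methylpropanamide
Product: 6 (S)-3-ArB-3-ArA-N-methoxy-N-methylpropanamide
Conditions: TBSCl (3 equiv), imidazole (6 equiv), DMF, rt → 40 °C
Reagents that add atoms: tert-butyldimethylsilyl chloride, CC(C)(C)[Si](C)(C)Cl
Why: Imidazole-promoted silylation of both phenols blocks relactonisation, later oxa-Michael addition to the enone and trapping of the ketenes in the key step.

Step 5
Reactants: 6 (S)-3-ArB-3-ArA-N-methoxy-N-methylpropanamide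
Product: 7 (S)-3-ArB-3-ArA-propanal
Conditions: i-Bu2AlH, THF, −78 °C; aq. potassium sodium tartrate
Reagents that add atoms: none
Why: Weinreb amide reduction stops at the chelated tetrahedral aluminate, which releases the aldehyde only on work-up, and the aryl bromide and silyl ethers survive at −78 °C.

Step 6
Reactants: 7 (S)-3-ArB-3-ArA-propanal
Product: 8 (S,E)-6-ArB-6-ArA-hex-3-en-2-one
Conditions: Ph3P=CHC(O)CH3, toluene, 80 °C
Reagents that add atoms: 1-(triphenylphosphoranylidene)propan-2-one, CC(=O)C=P(c1ccccc1)(c1ccccc1)c1ccccc1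
Why: Wittig olefination with the stabilised acetonyl ylide should give the E-enone under neutral conditions that cannot touch the β-stereocentre.

Step 7
Reactants: 8 (S,E)-6-ArB-6-ArA-hex-3-en-2-one
Product: 10 (S,E)-1-diazo-6-ArB-6-ArA-hex-3-en-2-one, via trifluoroacetyl diketone 9 (not isolated)
Conditions: LiN(SiMe3)2, THF, −78 °C, then CF3CO2CH2CF3; dilute HCl work-up; then MsN3, Et3N, H2O, MeCN, rt
Reagents that add atoms: methanesulfonyl azide, CS(=O)(=O)N=[N+]=[N-]
Why: In this detrifluoroacetylative (Regitz-type deacylative) diazo transfer, the kinetic cross-conjugated methyl enolate is trifluoroacetylated, and azide transfer to the activated methylene with loss of the trifluoroacetyl group gives the diazo ketone without exposing the enone to diazomethane.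

Step 8
Reactants: 11 ethyl formate
Product: 14 (triisopropylsilyloxy)acetylene, via lithium 2,2-dibromoethenolate 12 (not isolated), via lithium ethynolate 13 (not isolated)
Conditions: CH2Br2, lithium 2,2,6,6-tetramethylpiperidide, THF, −78 °C, then 11, then a second equiv of the amide; n-BuLi, −78 → 0 °C; i-Pr3SiCl, −78 °C → rt; distillation
Reagents that add atoms: dibromomethane, BrCBr; triisopropylsilyl chloride, CC(C)[Si](Cl)(C(C)C)C(C)C
Why: Proposed new method: dibromomethyllithium should add to the formate, the adduct should lose ethoxide under the second equivalent of amide to give enolate 12, and bromine–lithium exchange should trigger a Fritsch–Buttenberg–Wiechell-type 1,2-hydride shift of the α-bromo-α-lithio enolate to ynolate 13, which the bulky silyl chloride should capture on oxygen; the closest known reaction type is the Kowalski ester-to-ynolate homologation with triisopropylsilyl trapping to 1-silyloxyalkynes, in which carbon rather than hydrogen migrates, together with the Corey–Fuchs alkyne synthesis for the hydride shift.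

Step 9
Reactants: 10 (S,E)-1-diazo-6-ArB-6-ArA-hex-3-en-2-one; 14 (triisopropylsilyloxy)acetylene
Product: 19 (S)-2-(2-ArB-2-ArA-ethyl)-5-(TIPS-oxy)phenol, via alkenylketene 15 (not isolated), via 4-alkenylcyclobutenone 16 (not isolated), via dienylketene 17 (not isolated), via cyclohexa-2,4-dienone 18 (not isolated)
Conditions: 14 (2.5 equiv), ClCH2CH2Cl (0.05 M, degassed), hν (λ > 300 nm, Pyrex-filtered medium-pressure Hg lamp), rt; then 80 °C in the dark
Reagents that add atoms: none
Why: Light expels N2 from the diazo ketone with 1,2-shift of the alkenyl group (Wolff rearrangement) to give alkenylketene 15, whose carbonyl carbon is attacked by the unsubstituted, nucleophilic carbon of the silyloxyalkyne so that [2+2] cycloaddition closes cyclobutenone 16. Warming opens 16 by 4π conrotatory electrocyclic cleavage to dienylketene 17, ring C closes by thermal 6π disrotatory electrocyclisation between the ketene carbon and the former enone β-carbon, and dienone 18 tautomerises to the phenol. The closest known reaction type is the photochemical diazo ketone form of the Danheiser benzannulation with silyloxyalkynes, which gives resorcinol monosilyl ethers. No lasting stereocentre is formed, since the sp3 centres of 16 and 18 vanish on aromatisation and the existing (S) centre sits two saturated atoms from the reacting π system. The step needs the hydroxyl ortho and the silyloxy group para to the CH2 branch, and the polarisation of the ynol ether secures this because its β-carbon is the one that bonds to the ketene carbonyl carbon. Chemoselectivity rests on irradiating above 300 nm, where the diazo ketone absorbs and the aryl bromide does not, on both phenols being silylated so that no hydroxyl can trap the ketenes, and on excess alkyne and dilution to limit acylation of the product phenol.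

Step 10
Reactants: 20 3,5-dihydroxybenzaldehyde
Product: 21 3,5-bis(TBS-oxy)benzaldehyde
Conditions: TBSCl, imidazole, DMF, rt
Reagents that add atoms: tert-butyldimethylsilyl chloride, CC(C)(C)[Si](C)(C)Cl
Why: Standard imidazole-promoted silylation protects both phenols ahead of the basic ylide and matches the silyl protection used elsewhere for one final deprotection.

Step 11
Reactants: 21 3,5-bis(TBS-oxy)benzaldehyde
Product: 22 3,5-bis(TBS-oxy)styrene
Conditions: Ph3PCH3Br, KOt-Bu, THF, 0 °C → rt
Reagents that add atoms: methyltriphenylphosphonium bromide, C[P+](c1ccccc1)(c1ccccc1)c1ccccc1.[Br-]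
Why: Wittig methylenation of a non-enolisable aryl aldehyde is reliable and leaves aryl silyl ethers intact.

Step 12
Reactants: 19 (S)-2-(2-ArB-2-ArA-ethyl)-5-(TIPS-oxy)phenol; 22 3,5-bis(TBS-oxy)styrene
Product: 23 2-[(S)-2-[2-(TBS-oxy)-5-[(E)-3,5-bis(TBS-oxy)styryl]-3-methoxyphenyl]-2-ArA-ethyl]-5-(TIPS-oxy)phenol
Conditions: Pd2(dba)3 (2.5 mol%), [(t-Bu)3PH]BF4 (10 mol%), Cy2NMe, 1,4-dioxane, 80 °C
Reagents that add atoms: none
Why: In this Mizoroki–Heck coupling, zerovalent palladium bearing the bulky trialkylphosphine should add oxidatively to the electron-rich aryl bromide, insert the styrene at its terminal carbon and undergo syn β-hydride elimination to the E-stilbene, the amine base tolerating the free phenol and the silyl ethers.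

Step 13
Reactants: 23 penta-silylated stilbene from step 12
Product: 24 4-[(S)-2-[5-[(E)-3,5-dihydroxystyryl]-2-hydroxy-3-methoxyphenyl]-2-(4-hydroxy-3-methoxyphenyl)ethyl]benzene-1,3-diol (target)
Conditions: n-Bu4NF (6 equiv), AcOH (6 equiv), THF, 0 °C → rt, argon
Reagents that add atoms: none
Why: Fluoride cleaves all five aryl silyl ethers, and acetic acid buffering with exclusion of air protects the electron-rich polyphenolic stilbene from oxidation, leaving the methyl ethers, the alkene and the stereocentre untouched.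

**Compound list**

1 | 5-bromo-2-hydroxy-3-methoxybenzaldehyde | COc1cc(Br)cc(C=O)c1O | starting material
2 | 6-bromo-8-methoxy-2H-chromen-2-one | COc1cc(Br)cc2ccc(=O)oc12 | intermediate
3 | 4-hydroxy-3-methoxyphenylboronic acid | COc1cc(B(O)O)ccc1O | starting material
4 | (S)-6-bromo-4-(4-hydroxy-3-methoxyphenyl)-8-methoxychroman-2-one | COc1cc([C@H](CC(=O)O2)c3cc(Br)cc(OC)c32)ccc1O | intermediate
5 | (S)-3-(5-bromo-2-hydroxy-3-methoxyphenyl)-3-(4-hydroxy-3-methoxyphenyl)-N-methoxy-N-methylpropanamide | COc1cc([C@H](CC(=O)N(C)OC)c2cc(Br)cc(OC)c2O)ccc1O | intermediate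
6 | (S)-3-ArB-3-ArA-N-methoxy-N-methylpropanamide | COc1cc([C@H](CC(=O)N(C)OC)c2cc(Br)cc(OC)c2O[Si](C)(C)C(C)(C)C)ccc1O[Si](C)(C)C(C)(C)C | intermediate
7 | (S)-3-ArB-3-ArA-propanal | COc1cc([C@H](CC=O)c2cc(Br)cc(OC)c2O[Si](C)(C)C(C)(C)C)ccc1O[Si](C)(C)C(C)(C)C | intermediate
8 | (S,E)-6-ArB-6-ArA-hex-3-en-2-one | COc1cc([C@H](C/C=C/C(C)=O)c2cc(Br)cc(OC)c2O[Si](C)(C)C(C)(C)C)ccc1O[Si](C)(C)C(C)(C)C | intermediate
9 | (S,E)-8-ArB-8-ArA-1,1,1-trifluorooct-5-ene-2,4-dione | COc1cc([C@H](C/C=C/C(=O)CC(=O)C(F)(F)F)c2cc(Br)cc(OC)c2O[Si](C)(C)C(C)(C)C)ccc1O[Si](C)(C)C(C)(C)C | intermediate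
10 | (S,E)-1-diazo-6-ArB-6-ArA-hex-3-en-2-one | COc1cc([C@H](C/C=C/C(=O)C=[N+]=[N-])c2cc(Br)cc(OC)c2O[Si](C)(C)C(C)(C)C)ccc1O[Si](C)(C)C(C)(C)C | intermediate
11 | ethyl formate | CCOC=O | starting material
12 | lithium 2,2-dibromoethenolate | [Li+].[O-]C=C(Br)Br | intermediate
13 | lithium ethynolate | [Li+].[O-]C#C | intermediate
14 | (triisopropylsilyloxy)acetylene | C#CO[Si](C(C)C)(C(C)C)C(C)C | intermediate
15 | (S,E)-6-ArB-6-ArA-hexa-1,3-dien-1-one (alkenylketene) | COc1cc([C@H](C/C=C/C=C=O)c2cc(Br)cc(OC)c2O[Si](C)(C)C(C)(C)C)ccc1O[Si](C)(C)C(C)(C)C | intermediate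
16 | 4-[(S,E)-4-ArB-4-ArA-but-1-enyl]-3-(TIPS-oxy)cyclobut-2-en-1-one (both C4 epimers) | COc1cc([C@H](C/C=C/C2C(=O)C=C2O[Si](C(C)C)(C(C)C)C(C)C)c2cc(Br)cc(OC)c2O[Si](C)(C)C(C)(C)C)ccc1O[Si](C)(C)C(C)(C)C | intermediate
17 | (S,3E,5E)-8-ArB-8-ArA-3-(TIPS-oxy)octa-1,3,5-trien-1-one (dienylketene, ketenyl group cis to C5 across C3=C4) | COc1cc([C@H](C/C=C/C=C(/O[Si](C(C)C)(C(C)C)C(C)C)\C=C=O)c2cc(Br)cc(OC)c2O[Si](C)(C)C(C)(C)C)ccc1O[Si](C)(C)C(C)(C)C | intermediate
18 | 6-[(S)-2-ArB-2-ArA-ethyl]-3-(TIPS-oxy)cyclohexa-2,4-dien-1-one (both C6 epimers) | COc1cc([C@H](CC2C=CC(O[Si](C(C)C)(C(C)C)C(C)C)=CC2=O)c2cc(Br)cc(OC)c2O[Si](C)(C)C(C)(C)C)ccc1O[Si](C)(C)C(C)(C)C | intermediate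
19 | (S)-2-(2-ArB-2-ArA-ethyl)-5-(TIPS-oxy)phenol | COc1cc([C@H](Cc2ccc(O[Si](C(C)C)(C(C)C)C(C)C)cc2O)c2cc(Br)cc(OC)c2O[Si](C)(C)C(C)(C)C)ccc1O[Si](C)(C)C(C)(C)C | intermediate
20 | 3,5-dihydroxybenzaldehyde | O=Cc1cc(O)cc(O)c1 | starting material
21 | 3,5-bis(TBS-oxy)benzaldehyde | O=Cc1cc(O[Si](C)(C)C(C)(C)C)cc(O[Si](C)(C)C(C)(C)C)c1 | intermediate
22 | 3,5-bis(TBS-oxy)styrene | C=Cc1cc(O[Si](C)(C)C(C)(C)C)cc(O[Si](C)(C)C(C)(C)C)c1 | intermediate
23 | 2-[(S)-2-[2-(TBS-oxy)-5-[(E)-3,5-bis(TBS-oxy)styryl]-3-methoxyphenyl]-2-ArA-ethyl]-5-(TIPS-oxy)phenol | COc1cc([C@H](Cc2ccc(O[Si](C(C)C)(C(C)C)C(C)C)cc2O)c2cc(/C=C/c3cc(O[Si](C)(C)C(C)(C)C)cc(O[Si](C)(C)C(C)(C)C)c3)cc(OC)c2O[Si](C)(C)C(C)(C)C)ccc1O[Si](C)(C)C(C)(C)C | intermediate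
24 | 4-[(S)-2-[5-[(E)-3,5-dihydroxystyryl]-2-hydroxy-3-methoxyphenyl]-2-(4-hydroxy-3-methoxyphenyl)ethyl]benzene-1,3-diol | COc1cc([C@H](Cc2ccc(O)cc2O)c2cc(/C=C/c3cc(O)cc(O)c3)cc(OC)c2O)ccc1O | target

**Step count and risks**

Total steps: 13. Longest linear sequence: 10 steps (steps 1–7, 9, 12 and 13, from 1 to 24).

Steps most likely to fail:

1. Step 8 (proposed new method). The dibromomethyl carbenoid may add twice to the formate, the unhindered ynolate may be silylated on carbon to a silylketene, or the volatile, acid-sensitive ynol ether may be lost on isolation.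
 Fallback, setting out from 10 and commercial (trimethylsilyl)acetylene: lithiation with n-BuLi, oxidation of the acetylide with lithium tert-butyl peroxide and O-silylation of the resulting silylynolate with i-Pr3SiOTf should give 1-(triisopropylsilyloxy)-2-(trimethylsilyl)ethyne F1. F1 would replace 14 in the benzannulation with 10 under the step 9 conditions, the ynol ether polarisation again fixing the regiochemistry, to give the 3-trimethylsilyl analogue of 19, (S)-2-(2-ArB-2-ArA-ethyl)-5-(TIPS-oxy)-6-(trimethylsilyl)phenol F2. Ipso-protodesilylation of this doubly oxygen-activated arylsilane with CF3CO2H in CH2Cl2 at 0 °C would return the route at 19.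

2. Step 9. Photoreduction of the C–Br bond or carbene-type side reactions may compete with the Wolff rearrangement, and the product phenol may be acylated by the ketene intermediates.
 Fallback, setting out from 7 and generating the same ketene thermally without light: Wittig reaction with the ylide from (2-carboxyethyl)triphenylphosphonium bromide and NaN(SiMe3)2 should give (S,Z)-6-ArB-6-ArA-hex-3-enoic acid F3, and oxalyl chloride with catalytic DMF its acid chloride F4. Slow addition of Et3N to F4 and 14 in toluene (rt, then 80 °C) should dehydrochlorinate F4 to the Z isomer of alkenylketene 15, which enters the same cycloaddition, ring-opening and electrocyclisation cascade and returns the route at 19.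

3. Step 2. Carbometalation of the poorly electrophilic coumarin may be slow, the electron-rich boronic acid may protodeboronate, or facial selectivity may be insufficient.
 Fallback, setting out from 2 and 3 and separating C–C bond formation from the stereo-defining event: oxidative Heck arylation (Pd(OAc)2, 1,10-phenanthroline, O2, DMF, 80 °C; divalent palladium does not insert into the C–Br bond) should give 6-bromo-4-(4-hydroxy-3-methoxyphenyl)-8-methoxy-2H-chromen-2-one F5. Asymmetric copper hydride 1,4-reduction (Cu(OAc)2, the DTBM-SEGPHOS enantiomer that delivers hydride to the required face, (EtO)2MeSiH, t-BuOH, toluene, rt) should then return the route at 4.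

**Further compounds**

F1 | step 8 | 1-(triisopropylsilyloxy)-2-(trimethylsilyl)ethyne | C[Si](C)(C)C#CO[Si](C(C)C)(C(C)C)C(C)C
F2 | step 8 | (S)-2-(2-ArB-2-ArA-ethyl)-5-(TIPS-oxy)-6-(trimethylsilyl)phenol | COc1cc([C@H](Cc2ccc(O[Si](C(C)C)(C(C)C)C(C)C)c([Si](C)(C)C)c2O)c2cc(Br)cc(OC)c2O[Si](C)(C)C(C)(C)C)ccc1O[Si](C)(C)C(C)(C)C
F3 | step 9 | (S,Z)-6-ArB-6-ArA-hex-3-enoic acid | COc1cc([C@H](C/C=C\CC(=O)O)c2cc(Br)cc(OC)c2O[Si](C)(C)C(C)(C)C)ccc1O[Si](C)(C)C(C)(C)C
F4 | step 9 | (S,Z)-6-ArB-6-ArA-hex-3-enoyl chloride | COc1cc([C@H](C/C=C\CC(=O)Cl)c2cc(Br)cc(OC)c2O[Si](C)(C)C(C)(C)C)ccc1O[Si](C)(C)C(C)(C)C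
F5 | step 2 | 6-bromo-4-(4-hydroxy-3-methoxyphenyl)-8-methoxy-2H-chromen-2-one | COc1cc(-c2cc(=O)oc3c(OC)cc(Br)cc23)ccc1O
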